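**Retrosynthetic overview**
1. Enol senecioate (last bond): copper-catalysed C–O coupling of 3-methylbut-2-enoic acid with an (E)-alkenyltrifluoroborate, itself made from a C7 aldehyde by chromium-mediated boryl-olefination; final O-desilylation.
2. Dihydrofuran (second ring, proposed new step): domino Heck/oxa-Michael reaction of a 2-(hydroxymethyl)cyclohexenyl triflate with methyl vinyl ketone forms C7a–C1, O–C1 and the C1 stereocentre.
3. Cyclohexene (first ring): Dieckmann condensation to a β-keto ester, then enol triflate (fixes the tetrasubstituted C3a=C7a alkene); C4–OH from Noyori hydrogenation of an acyclic β-keto ester.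
4. C6/C7 (quaternary/tertiary pair): enantioselective Ireland–Claisen rearrangement of a geranyl 3-alkoxypropanoate; the new vinyl group becomes C5–C4 by hydroboration.
5. Order of events: acyclic C6/C7 pair → carbocycle → dihydrofuran → enol ester.

Locants C1, C3, C3a, C4–C7, C7a in the text are those of the 1,3,4,5,6,7-hexahydro-2-benzofuran core of the target (C1 carries the 2-oxopropyl group, C4 the hydroxyl, C6 is quaternary, C7 carries the enol ester).
Assumption: acid 2 is a catalogue compound and the bromodiazaborolidine of step 2 is made in one operation from the commercial (1R,2R)-bis-sulfonamide and BBr3.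
Assumption: the (4R,5R) boron reagent is taken to give the (2S,3S) acid; if the sense of induction is the opposite, the (4S,5S) reagent is used.

**Step 1**
Reactants: 1 geraniol; 2 3-[(4-methoxyphenyl)methoxy]propanoic acid
Product: 3 (2E)-3,7-dimethylocta-2,6-dien-1-yl 3-[(4-methoxyphenyl)methoxy]propanoate
Conditions: DCC, DMAP (cat.), CH2Cl2, 0 → 25 °C
Reagents that add atoms: none
Why: Steglich esterification of an unhindered primary allylic alcohol; no stereocentre is formed and the E-alkene is untouched.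

**Step 2**
Reactants: 3 (2E)-3,7-dimethylocta-2,6-dien-1-yl 3-[(4-methoxyphenyl)methoxy]propanoate
Product: 6 methyl (2S,3S)-3-ethenyl-2-{[(4-methoxyphenyl)methoxy]methyl}-3,7-dimethyloct-6-enoate, via boron ketene acetal 4 (not isolated), via carboxylic acid 5 (not isolated)
Conditions: (4R,5R)-2-bromo-1,3-bis{[3,5-bis(trifluoromethyl)phenyl]sulfonyl}-4,5-diphenyl-1,3,2-diazaborolidine (1.2 equiv), i-Pr2NEt, CH2Cl2, −78 °C then 4 °C, 48 h; H2O; then Me3SiCHN2, MeOH/PhMe, 0 °C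
Reagents that add atoms: trimethylsilyldiazomethane, C[Si](C)(C)C=[N+]=[N-]; the bromodiazaborolidine, BrB1N(S(=O)(=O)c2cc(cc(c2)C(F)(F)F)C(F)(F)F)[C@H](c2ccccc2)[C@@H](c2ccccc2)N1S(=O)(=O)c1cc(cc(c1)C(F)(F)F)C(F)(F)F (its boron unit is held only in 4)
Why: Enantioselective Ireland–Claisen rearrangement: soft enolisation gives the Z(O)-boron ketene acetal (CH2OPMB cis to O–B), whose chair [3,3] shift onto the E-geranyl unit (methyl axial, homoprenyl equatorial) sets the C6/C7 relative configuration, while the C2-symmetric sulfonamide ligand selects the enolate face and so the absolute configuration; the crude acid is methylated.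

**Step 3**
Reactants: 6 methyl (2S,3S)-3-ethenyl-2-{[(4-methoxyphenyl)methoxy]methyl}-3,7-dimethyloct-6-enoate
Product: 8 methyl (2S,3S)-3-(2-hydroxyethyl)-2-{[(4-methoxyphenyl)methoxy]methyl}-3,7-dimethyloct-6-enoate, via organoborane 7 (not isolated)
Conditions: 9-BBN, THF, 0 → 25 °C; then H2O2, aq. NaOAc, 0 → 25 °C
Reagents that add atoms: hydrogen peroxide, OO; 9-borabicyclo[3.3.1]nonane, B1C2CCCC1CCC2 (its boron is held only in 7)
Why: Anti-Markovnikov hydroboration–oxidation; 9-BBN adds only to the monosubstituted vinyl group and leaves the trisubstituted alkene and the ester, and no stereocentre is created.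

**Step 4**
Reactants: 8 methyl (2S,3S)-3-(2-hydroxyethyl)-2-{[(4-methoxyphenyl)methoxy]methyl}-3,7-dimethyloct-6-enoate
Product: 9 methyl (2S,3S)-2-{[(4-methoxyphenyl)methoxy]methyl}-3,7-dimethyl-3-(2-oxoethyl)oct-6-enoate
Conditions: Dess–Martin periodinane, NaHCO3, CH2Cl2, 0 → 25 °C
Reagents that add atoms: none
Why: Dess–Martin oxidation of a primary alcohol; the aldehyde α-carbon is a CH2 next to the quaternary centre, so nothing can epimerise.

**Step 5**
Reactants: 9 methyl (2S,3S)-2-{[(4-methoxyphenyl)methoxy]methyl}-3,7-dimethyl-3-(2-oxoethyl)oct-6-enoate; 10 ethyl diazoacetate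
Product: 11 1-ethyl 7-methyl (5S,6S)-6-{[(4-methoxyphenyl)methoxy]methyl}-5-methyl-5-(4-methylpent-3-en-1-yl)-3-oxoheptanedioate
Conditions: SnCl2 (10 mol %), CH2Cl2, 25 °C
Reagents that add atoms: none
Why: Roskamp homologation: Lewis-acid-promoted addition of the diazo ester to the aldehyde, then 1,2-hydride shift with loss of N2, gives the β-keto ester directly.

**Step 6**
Reactants: 11 1-ethyl 7-methyl (5S,6S)-6-{[(4-methoxyphenyl)methoxy]methyl}-5-methyl-5-(4-methylpent-3-en-1-yl)-3-oxoheptanedioate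
Product: 12 1-ethyl 7-methyl (3S,5S,6S)-3-hydroxy-6-{[(4-methoxyphenyl)methoxy]methyl}-5-methyl-5-(4-methylpent-3-en-1-yl)heptanedioate
Conditions: H2 (4 atm), RuCl2[(S)-BINAP] (1 mol %), EtOH, 50 °C
Reagents that add atoms: none
Why: Noyori asymmetric hydrogenation of a chelating β-keto ester; the (S)-BINAP catalyst delivers hydride with the same facial sense that turns methyl acetoacetate into the (S)-hydroxy ester, setting C4 as (S) under catalyst control while the isolated trisubstituted alkene is not reduced.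

**Step 7**
Reactants: 12 1-ethyl 7-methyl (3S,5S,6S)-3-hydroxy-6-{[(4-methoxyphenyl)methoxy]methyl}-5-methyl-5-(4-methylpent-3-en-1-yl)heptanedioate
Product: 13 1-ethyl 7-methyl (3S,5S,6S)-3-[(tert-butyldimethylsilyl)oxy]-6-{[(4-methoxyphenyl)methoxy]methyl}-5-methyl-5-(4-methylpent-3-en-1-yl)heptanedioate
Conditions: TBSOTf, 2,6-lutidine, CH2Cl2, −78 °C
Reagents that add atoms: tert-butyldimethylsilyl trifluoromethanesulfonate, CC(C)(C)[Si](C)(C)OS(=O)(=O)C(F)(F)F
Why: O-silylation of the secondary alcohol, which blocks lactonisation onto the methyl ester before the base-mediated ring closure.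

**Step 8**
Reactants: 13 1-ethyl 7-methyl (3S,5S,6S)-3-[(tert-butyldimethylsilyl)oxy]-6-{[(4-methoxyphenyl)methoxy]methyl}-5-methyl-5-(4-methylpent-3-en-1-yl)heptanedioate
Product: 14 ethyl (3S,4S,6S)-6-[(tert-butyldimethylsilyl)oxy]-2-hydroxy-3-{[(4-methoxyphenyl)methoxy]methyl}-4-methyl-4-(4-methylpent-3-en-1-yl)cyclohex-1-ene-1-carboxylate
Conditions: LiN(SiMe3)2 (2.5 equiv), THF, −78 → −30 °C; aq. NH4Cl
Reagents that add atoms: none
Why: Dieckmann condensation: the kinetic enolate of the unhindered CH2CO2Et group attacks the methyl ester 6-exo-trig (helped by the gem-dialkyl effect) and the product is held as its stabilised enolate, at a temperature where β-silyloxy elimination is slow; no new stereocentre (enolised β-keto ester).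

**Step 9**
Reactants: 14 ethyl (3S,4S,6S)-6-[(tert-butyldimethylsilyl)oxy]-2-hydroxy-3-{[(4-methoxyphenyl)methoxy]methyl}-4-methyl-4-(4-methylpent-3-en-1-yl)cyclohex-1-ene-1-carboxylate
Product: 15 ethyl (3S,4S,6S)-6-[(tert-butyldimethylsilyl)oxy]-3-{[(4-methoxyphenyl)methoxy]methyl}-4-methyl-4-(4-methylpent-3-en-1-yl)-2-[(trifluoromethanesulfonyl)oxy]cyclohex-1-ene-1-carboxylate
Conditions: NaH, THF, 0 °C; then PhNTf2, 0 → 25 °C
Reagents that add atoms: N-phenylbis(trifluoromethanesulfonimide), O=S(=O)(N(c1ccccc1)S(=O)(=O)C(F)(F)F)C(F)(F)F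
Why: O-triflation of the β-keto ester enolate; the ester fixes the enol triflate, and so the future tetrasubstituted C3a=C7a alkene, regiospecifically.

**Step 10**
Reactants: 15 ethyl (3S,4S,6S)-6-[(tert-butyldimethylsilyl)oxy]-3-{[(4-methoxyphenyl)methoxy]methyl}-4-methyl-4-(4-methylpent-3-en-1-yl)-2-[(trifluoromethanesulfonyl)oxy]cyclohex-1-ene-1-carboxylate
Product: 16 (3S,5S,6S)-3-[(tert-butyldimethylsilyl)oxy]-2-(hydroxymethyl)-6-{[(4-methoxyphenyl)methoxy]methyl}-5-methyl-5-(4-methylpent-3-en-1-yl)cyclohex-1-en-1-yl trifluoromethanesulfonate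
Conditions: i-Bu2AlH (3 equiv), CH2Cl2, −78 °C; aq. potassium sodium tartrate
Reagents that add atoms: none
Why: Hydride reduction of the conjugated ester to the allylic alcohol (C3); alkenyl triflates and silyl or benzyl ethers are inert to i-Bu2AlH at −78 °C.

**Step 11**
Reactants: 16 (3S,5S,6S)-3-[(tert-butyldimethylsilyl)oxy]-2-(hydroxymethyl)-6-{[(4-methoxyphenyl)methoxy]methyl}-5-methyl-5-(4-methylpent-3-en-1-yl)cyclohex-1-en-1-yl trifluoromethanesulfonate; 17 but-3-en-2-one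
Product: 19 1-[(1S,4S,6S,7R)-4-[(tert-butyldimethylsilyl)oxy]-7-{[(4-methoxyphenyl)methoxy]methyl}-6-methyl-6-(4-methylpent-3-en-1-yl)-1,3,4,5,6,7-hexahydro-2-benzofuran-1-yl]propan-2-one, via dienone 18 (not isolated)
Conditions: Pd(OAc)2 (5 mol %), PPh3 (10 mol %), Et3N, DMF, 60 °C; then DBU, 25 °C
Reagents that add atoms: none
Why: Proposed new method: a domino Heck alkenylation/oxa-Michael cyclisation, not yet shown for 2-(hydroxymethyl)cycloalk-1-enyl triflates: zerovalent palladium (formed from Pd(OAc)2/PPh3) adds oxidatively to the C7a–OTf bond, the alkenylpalladium inserts 17 at its CH2 terminus and β-hydride elimination gives (E)-dienone 18, whose C3 hydroxyl then adds 5-exo-trig to the enone β-carbon (C1) to close the 2,5-dihydrofuran; because the oxa-Michael step is reversible under DBU (retro-addition through the enolate), C1 should equilibrate to the isomer with the 2-oxopropyl group anti to the pseudoaxial C7 substituent (no syn 1,3-interaction across C7a), i.e. (1S); closest known reaction type: domino Heck/oxa-Michael and Heck/aza-Michael annulations of ortho-halobenzyl alcohols and amines with acrylates or enones to 1-substituted 1,3-dihydroisobenzofurans and isoindolines, together with Heck couplings of cycloalkenyl triflates with methyl vinyl ketone.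

**Step 12**
Reactants: 19 1-[(1S,4S,6S,7R)-4-[(tert-butyldimethylsilyl)oxy]-7-{[(4-methoxyphenyl)methoxy]methyl}-6-methyl-6-(4-methylpent-3-en-1-yl)-1,3,4,5,6,7-hexahydro-2-benzofuran-1-yl]propan-2-one
Product: 20 1-[(1S,4S,6S,7R)-4-[(tert-butyldimethylsilyl)oxy]-7-(hydroxymethyl)-6-methyl-6-(4-methylpent-3-en-1-yl)-1,3,4,5,6,7-hexahydro-2-benzofuran-1-yl]propan-2-one
Conditions: DDQ, CH2Cl2/aq. NaH2PO4–Na2HPO4 (pH 7), 0 °C
Reagents that add atoms: none
Why: Oxidative cleavage of the 4-methoxybenzyl ether (hydride abstraction at the electron-rich benzylic position, then hydrolysis); short reaction at 0 °C under buffer leaves the silyl ether, the ketone and the dihydrofuran untouched.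

**Step 13**
Reactants: 20 1-[(1S,4S,6S,7R)-4-[(tert-butyldimethylsilyl)oxy]-7-(hydroxymethyl)-6-methyl-6-(4-methylpent-3-en-1-yl)-1,3,4,5,6,7-hexahydro-2-benzofuran-1-yl]propan-2-one
Product: 21 (1S,4S,6S,7R)-4-[(tert-butyldimethylsilyl)oxy]-6-methyl-6-(4-methylpent-3-en-1-yl)-1-(2-oxopropyl)-1,3,4,5,6,7-hexahydro-2-benzofuran-7-carbaldehyde
Conditions: Dess–Martin periodinane, NaHCO3, CH2Cl2, 0 °C
Reagents that add atoms: none
Why: Buffered, non-basic Dess–Martin oxidation, so the C7 centre (α to the aldehyde and allylic) is neither epimerised nor moved into conjugation; the crude aldehyde is used at once.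

**Step 14**
Reactants: 21 (1S,4S,6S,7R)-4-[(tert-butyldimethylsilyl)oxy]-6-methyl-6-(4-methylpent-3-en-1-yl)-1-(2-oxopropyl)-1,3,4,5,6,7-hexahydro-2-benzofuran-7-carbaldehyde; 22 2-(dichloromethyl)-4,4,5,5-tetramethyl-1,3,2-dioxaborolane
Product: 23 1-[(1S,4S,6S,7R)-4-[(tert-butyldimethylsilyl)oxy]-6-methyl-6-(4-methylpent-3-en-1-yl)-7-[(E)-2-(4,4,5,5-tetramethyl-1,3,2-dioxaborolan-2-yl)ethenyl]-1,3,4,5,6,7-hexahydro-2-benzofuran-1-yl]propan-2-one
Conditions: CrCl2 (8 equiv), LiI, THF, 25 °C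
Reagents that add atoms: none
Why: Takai–Utimoto boryl-olefination: the geminal dichromium reagent from 22 adds to the aldehyde much faster than to the methyl ketone, and anti-periplanar elimination of the β-oxidochromium adduct gives the (E)-alkenylboronate under non-basic conditions that keep C7 intact.

**Step 15**
Reactants: 23 1-[(1S,4S,6S,7R)-4-[(tert-butyldimethylsilyl)oxy]-6-methyl-6-(4-methylpent-3-en-1-yl)-7-[(E)-2-(4,4,5,5-tetramethyl-1,3,2-dioxaborolan-2-yl)ethenyl]-1,3,4,5,6,7-hexahydro-2-benzofuran-1-yl]propan-2-one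
Product: 24 potassium {(E)-2-[(1S,4S,6S,7R)-4-[(tert-butyldimethylsilyl)oxy]-6-methyl-6-(4-methylpent-3-en-1-yl)-1-(2-oxopropyl)-1,3,4,5,6,7-hexahydro-2-benzofuran-7-yl]ethenyl}trifluoroborate
Conditions: KHF2, MeOH/H2O, 25 °C
Reagents that add atoms: potassium hydrogen difluoride, [K+].F[H-]F
Why: Ligand exchange at boron (pinacol for fluoride) with retention of the E-alkene; secondary alkyl silyl ethers survive KHF2 at room temperature.

**Step 16**
Reactants: 24 potassium {(E)-2-[(1S,4S,6S,7R)-4-[(tert-butyldimethylsilyl)oxy]-6-methyl-6-(4-methylpent-3-en-1-yl)-1-(2-oxopropyl)-1,3,4,5,6,7-hexahydro-2-benzofuran-7-yl]ethenyl}trifluoroborate; 25 3-methylbut-2-enoic acid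
Product: 26 (E)-2-[(1S,4S,6S,7R)-4-[(tert-butyldimethylsilyl)oxy]-6-methyl-6-(4-methylpent-3-en-1-yl)-1-(2-oxopropyl)-1,3,4,5,6,7-hexahydro-2-benzofuran-7-yl]ethenyl 3-methylbut-2-enoate
Conditions: CuBr (10 mol %), DMAP (20 mol %), 4 Å molecular sieves, O2 (1 atm), CH2Cl2, 40 °C
Reagents that add atoms: none
Why: Chan–Lam-type oxidative C–O coupling of an alkenyltrifluoroborate with a carboxylic acid (transmetallation to copper, carboxylate binding, oxidation, C–O reductive elimination), which is stereoretentive and so gives the (E)-enol ester.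

**Step 17**
Reactants: 26 (E)-2-[(1S,4S,6S,7R)-4-[(tert-butyldimethylsilyl)oxy]-6-methyl-6-(4-methylpent-3-en-1-yl)-1-(2-oxopropyl)-1,3,4,5,6,7-hexahydro-2-benzofuran-7-yl]ethenyl 3-methylbut-2-enoate
Product: 27 (E)-2-[(1S,4S,6S,7R)-4-hydroxy-6-methyl-6-(4-methylpent-3-en-1-yl)-1-(2-oxopropyl)-1,3,4,5,6,7-hexahydro-2-benzofuran-7-yl]ethenyl 3-methylbut-2-enoate
Conditions: HF·pyridine, pyridine, THF, 0 → 25 °C
Reagents that add atoms: none
Why: Fluoride-mediated desilylation under buffered, weakly acidic conditions that leave the enol ester, the β-alkoxy ketone and all four stereocentres untouched.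

**Compound list**
1 | geraniol, (2E)-3,7-dimethylocta-2,6-dien-1-ol | CC(C)=CCC/C(C)=C/CO | starting material
2 | 3-[(4-methoxyphenyl)methoxy]propanoic acid | COc1ccc(COCCC(=O)O)cc1 | starting material
3 | (2E)-3,7-dimethylocta-2,6-dien-1-yl 3-[(4-methoxyphenyl)methoxy]propanoate | COc1ccc(COCCC(=O)OC/C=C(\C)CCC=C(C)C)cc1 | intermediate
4 | (4R,5R)-1,3-bis{[3,5-bis(trifluoromethyl)phenyl]sulfonyl}-2-({(1E)-1-{[(2E)-3,7-dimethylocta-2,6-dien-1-yl]oxy}-3-[(4-methoxyphenyl)methoxy]prop-1-en-1-yl}oxy)-4,5-diphenyl-1,3,2-diazaborolidine (boron ketene acetal, CH2OPMB cis to O–B) | COc1ccc(COC/C=C(/OC/C=C(\C)CCC=C(C)C)OB2N(S(=O)(=O)c3cc(cc(c3)C(F)(F)F)C(F)(F)F)[C@H](c3ccccc3)[C@@H](c3ccccc3)N2S(=O)(=O)c2cc(cc(c2)C(F)(F)F)C(F)(F)F)cc1 | intermediate (not isolated)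
5 | (2S,3S)-3-ethenyl-2-{[(4-methoxyphenyl)methoxy]methyl}-3,7-dimethyloct-6-enoic acid | OC(=O)[C@H](COCc1ccc(OC)cc1)[C@@](C)(CCC=C(C)C)C=C | intermediate (not isolated)
6 | methyl (2S,3S)-3-ethenyl-2-{[(4-methoxyphenyl)methoxy]methyl}-3,7-dimethyloct-6-enoate | COC(=O)[C@H](COCc1ccc(OC)cc1)[C@@](C)(CCC=C(C)C)C=C | intermediate
7 | methyl (2S,3R)-3-[2-(9-borabicyclo[3.3.1]nonan-9-yl)ethyl]-2-{[(4-methoxyphenyl)methoxy]methyl}-3,7-dimethyloct-6-enoate | COC(=O)[C@H](COCc1ccc(OC)cc1)[C@@](C)(CCC=C(C)C)CCB1C2CCCC1CCC2 | intermediate (not isolated)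
8 | methyl (2S,3S)-3-(2-hydroxyethyl)-2-{[(4-methoxyphenyl)methoxy]methyl}-3,7-dimethyloct-6-enoate | COC(=O)[C@H](COCc1ccc(OC)cc1)[C@@](C)(CCC=C(C)C)CCO | intermediate
9 | methyl (2S,3S)-2-{[(4-methoxyphenyl)methoxy]methyl}-3,7-dimethyl-3-(2-oxoethyl)oct-6-enoate | COC(=O)[C@H](COCc1ccc(OC)cc1)[C@@](C)(CCC=C(C)C)CC=O | intermediate
10 | ethyl diazoacetate | CCOC(=O)C=[N+]=[N-] | starting material
11 | 1-ethyl 7-methyl (5S,6S)-6-{[(4-methoxyphenyl)methoxy]methyl}-5-methyl-5-(4-methylpent-3-en-1-yl)-3-oxoheptanedioate | COC(=O)[C@H](COCc1ccc(OC)cc1)[C@@](C)(CCC=C(C)C)CC(=O)CC(=O)OCC | intermediate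
12 | 1-ethyl 7-methyl (3S,5S,6S)-3-hydroxy-6-{[(4-methoxyphenyl)methoxy]methyl}-5-methyl-5-(4-methylpent-3-en-1-yl)heptanedioate | COC(=O)[C@H](COCc1ccc(OC)cc1)[C@@](C)(CCC=C(C)C)C[C@H](O)CC(=O)OCC | intermediate
13 | 1-ethyl 7-methyl (3S,5S,6S)-3-[(tert-butyldimethylsilyl)oxy]-6-{[(4-methoxyphenyl)methoxy]methyl}-5-methyl-5-(4-methylpent-3-en-1-yl)heptanedioate | COC(=O)[C@H](COCc1ccc(OC)cc1)[C@@](C)(CCC=C(C)C)C[C@H](O[Si](C)(C)C(C)(C)C)CC(=O)OCC | intermediate
14 | ethyl (3S,4S,6S)-6-[(tert-butyldimethylsilyl)oxy]-2-hydroxy-3-{[(4-methoxyphenyl)methoxy]methyl}-4-methyl-4-(4-methylpent-3-en-1-yl)cyclohex-1-ene-1-carboxylate (enol form of the β-keto ester) | CCOC(=O)C1=C(O)[C@H](COCc2ccc(OC)cc2)[C@@](C)(CCC=C(C)C)C[C@@H]1O[Si](C)(C)C(C)(C)C | intermediate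
15 | ethyl (3S,4S,6S)-6-[(tert-butyldimethylsilyl)oxy]-3-{[(4-methoxyphenyl)methoxy]methyl}-4-methyl-4-(4-methylpent-3-en-1-yl)-2-[(trifluoromethanesulfonyl)oxy]cyclohex-1-ene-1-carboxylate | CCOC(=O)C1=C(OS(=O)(=O)C(F)(F)F)[C@H](COCc2ccc(OC)cc2)[C@@](C)(CCC=C(C)C)C[C@@H]1O[Si](C)(C)C(C)(C)C | intermediate
16 | (3S,5S,6S)-3-[(tert-butyldimethylsilyl)oxy]-2-(hydroxymethyl)-6-{[(4-methoxyphenyl)methoxy]methyl}-5-methyl-5-(4-methylpent-3-en-1-yl)cyclohex-1-en-1-yl trifluoromethanesulfonate | OCC1=C(OS(=O)(=O)C(F)(F)F)[C@H](COCc2ccc(OC)cc2)[C@@](C)(CCC=C(C)C)C[C@@H]1O[Si](C)(C)C(C)(C)C | intermediate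
17 | but-3-en-2-one (methyl vinyl ketone) | CC(=O)C=C | starting material
18 | (3E)-4-[(3S,5S,6R)-3-[(tert-butyldimethylsilyl)oxy]-2-(hydroxymethyl)-6-{[(4-methoxyphenyl)methoxy]methyl}-5-methyl-5-(4-methylpent-3-en-1-yl)cyclohex-1-en-1-yl]but-3-en-2-one | OCC1=C(/C=C/C(C)=O)[C@H](COCc2ccc(OC)cc2)[C@@](C)(CCC=C(C)C)C[C@@H]1O[Si](C)(C)C(C)(C)C | intermediate (not isolated)
19 | 1-[(1S,4S,6S,7R)-4-[(tert-butyldimethylsilyl)oxy]-7-{[(4-methoxyphenyl)methoxy]methyl}-6-methyl-6-(4-methylpent-3-en-1-yl)-1,3,4,5,6,7-hexahydro-2-benzofuran-1-yl]propan-2-one | CC(=O)C[C@@H]1OCC2=C1[C@H](COCc3ccc(OC)cc3)[C@@](C)(CCC=C(C)C)C[C@@H]2O[Si](C)(C)C(C)(C)C | intermediate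
20 | 1-[(1S,4S,6S,7R)-4-[(tert-butyldimethylsilyl)oxy]-7-(hydroxymethyl)-6-methyl-6-(4-methylpent-3-en-1-yl)-1,3,4,5,6,7-hexahydro-2-benzofuran-1-yl]propan-2-one | CC(=O)C[C@@H]1OCC2=C1[C@H](CO)[C@@](C)(CCC=C(C)C)C[C@@H]2O[Si](C)(C)C(C)(C)C | intermediate
21 | (1S,4S,6S,7R)-4-[(tert-butyldimethylsilyl)oxy]-6-methyl-6-(4-methylpent-3-en-1-yl)-1-(2-oxopropyl)-1,3,4,5,6,7-hexahydro-2-benzofuran-7-carbaldehyde | CC(=O)C[C@@H]1OCC2=C1[C@H](C=O)[C@@](C)(CCC=C(C)C)C[C@@H]2O[Si](C)(C)C(C)(C)C | intermediate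
22 | 2-(dichloromethyl)-4,4,5,5-tetramethyl-1,3,2-dioxaborolane | ClC(Cl)B1OC(C)(C)C(C)(C)O1 | starting material
23 | 1-[(1S,4S,6S,7R)-4-[(tert-butyldimethylsilyl)oxy]-6-methyl-6-(4-methylpent-3-en-1-yl)-7-[(E)-2-(4,4,5,5-tetramethyl-1,3,2-dioxaborolan-2-yl)ethenyl]-1,3,4,5,6,7-hexahydro-2-benzofuran-1-yl]propan-2-one | CC(=O)C[C@@H]1OCC2=C1[C@H](/C=C/B3OC(C)(C)C(C)(C)O3)[C@@](C)(CCC=C(C)C)C[C@@H]2O[Si](C)(C)C(C)(C)C | intermediate
24 | potassium {(E)-2-[(1S,4S,6S,7R)-4-[(tert-butyldimethylsilyl)oxy]-6-methyl-6-(4-methylpent-3-en-1-yl)-1-(2-oxopropyl)-1,3,4,5,6,7-hexahydro-2-benzofuran-7-yl]ethenyl}trifluoroborate | CC(=O)C[C@@H]1OCC2=C1[C@H](/C=C/[B-](F)(F)F)[C@@](C)(CCC=C(C)C)C[C@@H]2O[Si](C)(C)C(C)(C)C.[K+] | intermediate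
25 | 3-methylbut-2-enoic acid | CC(C)=CC(=O)O | starting material
26 | (E)-2-[(1S,4S,6S,7R)-4-[(tert-butyldimethylsilyl)oxy]-6-methyl-6-(4-methylpent-3-en-1-yl)-1-(2-oxopropyl)-1,3,4,5,6,7-hexahydro-2-benzofuran-7-yl]ethenyl 3-methylbut-2-enoate | CC(=O)C[C@@H]1OCC2=C1[C@H](/C=C/OC(=O)C=C(C)C)[C@@](C)(CCC=C(C)C)C[C@@H]2O[Si](C)(C)C(C)(C)C | intermediate
27 | (E)-2-[(1S,4S,6S,7R)-4-hydroxy-6-methyl-6-(4-methylpent-3-en-1-yl)-1-(2-oxopropyl)-1,3,4,5,6,7-hexahydro-2-benzofuran-7-yl]ethenyl 3-methylbut-2-enoate (CNP0260614.2) | CC(=O)C[C@@H]1OCC2=C1[C@H](/C=C/OC(=O)C=C(C)C)[C@@](C)(CCC=C(C)C)C[C@@H]2O | target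

**Totals and risk**
Total step count: 17. Longest linear sequence: 17 steps (1 → 27); compounds 2, 10, 17, 22 and 25 enter as purchased partners.

Three steps most likely to fail:

Step 2 (enantioselective Ireland–Claisen). The rearrangement has to build a quaternary carbon from a β-alkoxy ester with full reagent control of the absolute sense. Fallback (known chemistry), setting out from 3: a classical Ireland–Claisen rearrangement with LiN(i-Pr)2 and Me3SiCl in THF/DMPU (Z(O)-enolate conditions, −78 → 25 °C) followed by aqueous hydrolysis gives the racemic acid F1 with the same relative configuration. Classical resolution by crystallisation with 1-phenylethanamine of the appropriate handedness gives the ammonium salt F2 of the (2S,3S)-acid. Acidification returns acid 5, and Me3SiCHN2 brings the material back to the route at 6.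

Step 8 (Dieckmann condensation). The acceptor ester is hindered, and the ester enolate carries a β-silyloxy group that can be lost by E1cB elimination. Fallback (known chemistry), setting out from 12: the unprotected hydroxy diester is treated with LiN(i-Pr)2 (3.2 equiv) in THF (−78 → 0 °C). The alkoxide–enolate dianion cannot undergo β-elimination, and any lactone formed reversibly is funnelled by the irreversible Dieckmann closure to the dihydroxy enol ester F3. Silylation of F3 (TBSOTf, 2,6-lutidine, then aq. citric acid to cleave any enol silyl ether) comes back to the route at 14.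

Step 11 (proposed new domino Heck/oxa-Michael reaction). The primary alcohol of 16 could add to 17 before the Heck step, the hindered triflate could couple slowly, and the C1 ratio depends on thermodynamic equilibration. Fallback (known chemistry), setting out from 16: palladium-catalysed intramolecular alkoxycarbonylation (Pd(PPh3)4, CO 1 atm, Et3N, MeCN, 60 °C) gives the butenolide F4. Partial reduction with i-Bu2AlH (1.1 equiv, CH2Cl2, −78 °C) gives the lactol F5. Wittig olefination of its ring-opened hydroxy-enal form with Ph3P=CHC(O)CH3 (PhMe, 80 °C) gives dienone 18, which closes by oxa-Michael addition (DBU, 25 °C) and comes back to the route at 19.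

**Further compounds**
F1 | step 2 | rac-(2S,3S)-3-ethenyl-2-{[(4-methoxyphenyl)methoxy]methyl}-3,7-dimethyloct-6-enoic acid (racemate of 5) | OC(=O)[C@H](COCc1ccc(OC)cc1)[C@@](C)(CCC=C(C)C)C=C.OC(=O)[C@@H](COCc1ccc(OC)cc1)[C@](C)(CCC=C(C)C)C=C
F2 | step 2 | 1-phenylethan-1-aminium (2S,3S)-3-ethenyl-2-{[(4-methoxyphenyl)methoxy]methyl}-3,7-dimethyloct-6-enoate (one enantiomer of the amine, its configuration not encoded in the SMILES) | CC([NH3+])c1ccccc1.[O-]C(=O)[C@H](COCc1ccc(OC)cc1)[C@@](C)(CCC=C(C)C)C=C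
F3 | step 8 | ethyl (3S,4S,6S)-2,6-dihydroxy-3-{[(4-methoxyphenyl)methoxy]methyl}-4-methyl-4-(4-methylpent-3-en-1-yl)cyclohex-1-ene-1-carboxylate | CCOC(=O)C1=C(O)[C@H](COCc2ccc(OC)cc2)[C@@](C)(CCC=C(C)C)C[C@@H]1O
F4 | step 11 | (4S,6S,7R)-4-[(tert-butyldimethylsilyl)oxy]-7-{[(4-methoxyphenyl)methoxy]methyl}-6-methyl-6-(4-methylpent-3-en-1-yl)-4,5,6,7-tetrahydro-2-benzofuran-1(3H)-one | O=C1OCC2=C1[C@H](COCc3ccc(OC)cc3)[C@@](C)(CCC=C(C)C)C[C@@H]2O[Si](C)(C)C(C)(C)C
F5 | step 11 | (4S,6S,7R)-4-[(tert-butyldimethylsilyl)oxy]-7-{[(4-methoxyphenyl)methoxy]methyl}-6-methyl-6-(4-methylpent-3-en-1-yl)-1,3,4,5,6,7-hexahydro-2-benzofuran-1-ol (both C1 epimers) | OC1OCC2=C1[C@H](COCc3ccc(OC)cc3)[C@@](C)(CCC=C(C)C)C[C@@H]2O[Si](C)(C)C(C)(C)C
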